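**Retrosynthetic overview**
- The last bond made is C15–O: a lipoxygenase-type dioxygenation of the all-cis eicosapentaenoyl phloroglucinol sets 15S and moves the 14Z olefin into the 11Z,13E diene; O–O reduction then gives the target.
- The all-cis triol ketone comes from its tris-MOM ether by acid methanolysis.
- The aryl–acyl bond comes from ortho-lithiated 1,3,5-tris(methoxymethoxy)benzene and the Weinreb amide of eicosapentaenoic acid.
- Building blocks are ethyl eicosapentaenoate and phloroglucinol; no ring is formed, the arene is bought.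

Assumption: ethyl eicosapentaenoate (icosapent ethyl), phloroglucinol and soybean lipoxygenase-1 are taken as commercial; all polyene intermediates are handled under argon, cold, in the dark, with a trace of BHT.

**Step 1**
Reactants: 1 ethyl (5Z,8Z,11Z,14Z,17Z)-icosa-5,8,11,14,17-pentaenoate
Product: 2 (5Z,8Z,11Z,14Z,17Z)-N-methoxy-N-methylicosa-5,8,11,14,17-pentaenamide
Conditions: MeNH(OMe)·HCl (1.5 equiv), i-PrMgCl (3.0 equiv), THF, –20 °C to 0 °C; aq NH4Cl
Reagents that add atoms: N,O-dimethylhydroxylamine hydrochloride, CNOC.Cl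
Why: The magnesium amide made in the flask substitutes the unhindered ethyl ester quickly at low temperature (nucleophilic acyl substitution, Weinreb amide synthesis) and leaves the non-conjugated Z-olefins untouched.

**Step 2**
Reactants: 3 phloroglucinol (benzene-1,3,5-triol)
Product: 4 1,3,5-tris(methoxymethoxy)benzene
Conditions: NaH (3.6 equiv), MOMCl (3.6 equiv), DMF, 0 °C to rt
Reagents that add atoms: chloromethyl methyl ether, COCCl
Why: Williamson-type O-alkylation of the phenoxides with the hard electrophile MOMCl gives the tris-ether and favours O- over C-alkylation.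

**Step 3**
Reactants: 4 1,3,5-tris(methoxymethoxy)benzene; 2 (5Z,8Z,11Z,14Z,17Z)-N-methoxy-N-methylicosa-5,8,11,14,17-pentaenamide
Product: 7 (5Z,8Z,11Z,14Z,17Z)-1-[2,4,6-tris(methoxymethoxy)phenyl]icosa-5,8,11,14,17-pentaen-1-one, via aryllithium 5 (not isolated), via lithium hemiaminal adduct 6 (not isolated)
Conditions: 4 (1.3 equiv), n-BuLi (1.25 equiv), THF, 0 °C, 1 h; then 2 (1.0 equiv), –78 °C to –20 °C; AcOH, then H2O
Reagents that add atoms: none
Why: Directed ortho-metalation between two OMOM groups gives aryllithium 5, which adds once to the Weinreb amide because chelated adduct 6 survives until the quench (Weinreb ketone synthesis).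

**Step 4**
Reactants: 7 (5Z,8Z,11Z,14Z,17Z)-1-[2,4,6-tris(methoxymethoxy)phenyl]icosa-5,8,11,14,17-pentaen-1-one
Product: 8 (5Z,8Z,11Z,14Z,17Z)-1-(2,4,6-trihydroxyphenyl)icosa-5,8,11,14,17-pentaen-1-one
Conditions: conc. aq HCl (cat.), MeOH/THF 4:1 (dilute), 45 °C, argon, BHT (trace)
Reagents that add atoms: none
Why: Acid-catalysed acetal methanolysis removes the three MOM groups as dimethoxymethane, and skipped Z-polyenes tolerate methanolic HCl as in routine fatty acid methanolysis.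

**Step 5**
Reactants: 8 (5Z,8Z,11Z,14Z,17Z)-1-(2,4,6-trihydroxyphenyl)icosa-5,8,11,14,17-pentaen-1-one
Product: 10 (5Z,8Z,11Z,13E,15S,17Z)-15-hydroxy-1-(2,4,6-trihydroxyphenyl)icosa-5,8,11,13,17-pentaen-1-one, via 15S-hydroperoxide 9 (not isolated)
Conditions: soybean lipoxygenase-1 (Glycine max, non-heme iron dioxygenase), O2 (1 atm), 0.1 M Na2B4O7 buffer pH 9.0 (5% EtOH, 0.3 mM substrate), 4 °C, stopped at one equivalent of O2 (HPLC); then TCEP (neutral aq solution, 1.5 equiv), 4 °C; extraction at pH 5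
Reagents that add atoms: dioxygen, O=O
Why: Proposed new method: soybean lipoxygenase-1 has not been shown to accept an acylphloroglucinol, but it reads its substrates from the methyl end, so its trivalent iron hydroxide cofactor should abstract the pro-S hydrogen of bis-allylic C13 by proton-coupled electron transfer, O2 should then add antarafacially at C15 of the C11–C15 pentadienyl radical to give the 15S peroxyl radical with the 11Z,13E diene, the divalent iron returns the electron to give hydroperoxide 9, and the phosphine reduces the O–O bond with retention at C15; at pH 9 the acylphloroglucinol (a vinylogous acid, pKa about 8) is a mono-anion that imitates the carboxylate head group, and with only meta-related hydroxyls and a deactivating acyl group it should not reduce the active trivalent iron as catechols do; the closest known reaction type is the 15S-dioxygenation by the same enzyme of eicosapentaenoic and arachidonic acids and of head-group-modified analogues such as arachidonoyl ethanolamide.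

**Compound list**
1 | ethyl (5Z,8Z,11Z,14Z,17Z)-icosa-5,8,11,14,17-pentaenoate | CC/C=C\C/C=C\C/C=C\C/C=C\C/C=C\CCCC(=O)OCC | starting material
2 | (5Z,8Z,11Z,14Z,17Z)-N-methoxy-N-methylicosa-5,8,11,14,17-pentaenamide | CC/C=C\C/C=C\C/C=C\C/C=C\C/C=C\CCCC(=O)N(C)OC | intermediate
3 | phloroglucinol (benzene-1,3,5-triol) | Oc1cc(O)cc(O)c1 | starting material
4 | 1,3,5-tris(methoxymethoxy)benzene | COCOc1cc(OCOC)cc(OCOC)c1 | intermediate
5 | 2,4,6-tris(methoxymethoxy)phenyllithium | [Li]c1c(OCOC)cc(OCOC)cc1OCOC | intermediate (not isolated)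
6 | lithium (5Z,8Z,11Z,14Z,17Z)-1-[methoxy(methyl)amino]-1-[2,4,6-tris(methoxymethoxy)phenyl]icosa-5,8,11,14,17-pentaen-1-olate (racemic at C1) | CC/C=C\C/C=C\C/C=C\C/C=C\C/C=C\CCCC(O[Li])(N(C)OC)c1c(OCOC)cc(OCOC)cc1OCOC | intermediate (not isolated)
7 | (5Z,8Z,11Z,14Z,17Z)-1-[2,4,6-tris(methoxymethoxy)phenyl]icosa-5,8,11,14,17-pentaen-1-one | CC/C=C\C/C=C\C/C=C\C/C=C\C/C=C\CCCC(=O)c1c(OCOC)cc(OCOC)cc1OCOC | intermediate
8 | (5Z,8Z,11Z,14Z,17Z)-1-(2,4,6-trihydroxyphenyl)icosa-5,8,11,14,17-pentaen-1-one | CC/C=C\C/C=C\C/C=C\C/C=C\C/C=C\CCCC(=O)c1c(O)cc(O)cc1O | intermediate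
9 | (5Z,8Z,11Z,13E,15S,17Z)-15-hydroperoxy-1-(2,4,6-trihydroxyphenyl)icosa-5,8,11,13,17-pentaen-1-one | CC/C=C\C[C@H](OO)/C=C/C=C\C/C=C\C/C=C\CCCC(=O)c1c(O)cc(O)cc1O | intermediate (not isolated)
10 | (5Z,8Z,11Z,13E,15S,17Z)-15-hydroxy-1-(2,4,6-trihydroxyphenyl)icosa-5,8,11,13,17-pentaen-1-one (CNP0104813.2) | CC/C=C\C[C@H](O)/C=C/C=C\C/C=C\C/C=C\CCCC(=O)c1c(O)cc(O)cc1O | target

**Step count**
Total steps: 5. Longest linear sequence: 4 (1 → 2 → 7 → 8 → 10).

**Three steps most likely to fail** (step 5 is the most uncertain)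

Step 3. The doubly ortho-substituted aryllithium may deprotonate or demethoxylate the Weinreb amide instead of adding. The fallback sets out from 2 and comes back at 7. Amide 2 is reduced with i-Bu2AlH (THF, –78 °C) to (5Z,8Z,11Z,14Z,17Z)-icosa-5,8,11,14,17-pentaenal F1. Aryllithium 5, made from 4 as in step 3, adds to this far more reactive electrophile at –78 °C to give racemic (5Z,8Z,11Z,14Z,17Z)-1-[2,4,6-tris(methoxymethoxy)phenyl]icosa-5,8,11,14,17-pentaen-1-ol F2. Dess–Martin periodinane with NaHCO3 in CH2Cl2 at 0 °C then oxidises F2 to ketone 7.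

Step 4. Formaldehyde equivalents released from the MOM groups may bridge the electron-rich phloroglucinol rings, and the acid may slowly isomerise the polyene. The fallback sets out from 3 and 2 and comes back at 8; it replaces acetal protection by silyl protection that is removed with fluoride.
- Phloroglucinol 3 with TBSCl and imidazole in DMF gives 1,3,5-tris(tert-butyldimethylsilyloxy)benzene F3.
- NBS in CH2Cl2 at 0 °C gives 2-bromo-1,3,5-tris(tert-butyldimethylsilyloxy)benzene F4.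
- t-BuLi (2 equiv) in Et2O at –78 °C, with short contact so that the O-to-C silyl shift does not compete, gives 2,4,6-tris(tert-butyldimethylsilyloxy)phenyllithium F5.
- F5 adds to 2 through the lithium hemiaminal adduct F6 and, after an AcOH quench, gives (5Z,8Z,11Z,14Z,17Z)-1-[2,4,6-tris(tert-butyldimethylsilyloxy)phenyl]icosa-5,8,11,14,17-pentaen-1-one F7.
- TBAF buffered with AcOH in THF at 0 °C gives 8.

Step 5. The enzyme may not bind the aryl ketone head group, the phenol may slow the iron cycle, or a second dioxygenation may compete. The fallback uses only known chemistry, sets out from 1 and comes back at 10; the oxygenation is moved to the free acid, the established substrate.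
- LiOH in THF/H2O hydrolyses 1 to (5Z,8Z,11Z,14Z,17Z)-icosa-5,8,11,14,17-pentaenoic acid F8.
- Soybean lipoxygenase-1 with O2 in Na2B4O7 buffer at pH 9 gives (5Z,8Z,11Z,13E,15S,17Z)-15-hydroperoxyicosa-5,8,11,13,17-pentaenoic acid F9, reduced in the same pot with NaBH4 to (5Z,8Z,11Z,13E,15S,17Z)-15-hydroxyicosa-5,8,11,13,17-pentaenoic acid F10.
- MeNH(OMe)·HCl, EDC·HCl and N-methylmorpholine in CH2Cl2 give (5Z,8Z,11Z,13E,15S,17Z)-15-hydroxy-N-methoxy-N-methylicosa-5,8,11,13,17-pentaenamide F11.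
- TBSCl and imidazole give (5Z,8Z,11Z,13E,15S,17Z)-15-(tert-butyldimethylsilyloxy)-N-methoxy-N-methylicosa-5,8,11,13,17-pentaenamide F12.
- The aryllithium F5 of the step 4 fallback adds through the lithium hemiaminal adduct F13 to give (5Z,8Z,11Z,13E,15S,17Z)-15-(tert-butyldimethylsilyloxy)-1-[2,4,6-tris(tert-butyldimethylsilyloxy)phenyl]icosa-5,8,11,13,17-pentaen-1-one F14.
- TBAF/AcOH in THF (0 °C to rt) removes all four silyl groups without touching the acid-labile dienyl carbinol and gives 10.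

**Further compounds**
F1 | step 3 | (5Z,8Z,11Z,14Z,17Z)-icosa-5,8,11,14,17-pentaenal | CC/C=C\C/C=C\C/C=C\C/C=C\C/C=C\CCCC=O
F2 | step 3 | (5Z,8Z,11Z,14Z,17Z)-1-[2,4,6-tris(methoxymethoxy)phenyl]icosa-5,8,11,14,17-pentaen-1-ol (racemic) | CC/C=C\C/C=C\C/C=C\C/C=C\C/C=C\CCCC(O)c1c(OCOC)cc(OCOC)cc1OCOC
F3 | step 4 | 1,3,5-tris(tert-butyldimethylsilyloxy)benzene | CC(C)(C)[Si](C)(C)Oc1cc(O[Si](C)(C)C(C)(C)C)cc(O[Si](C)(C)C(C)(C)C)c1
F4 | step 4 | 2-bromo-1,3,5-tris(tert-butyldimethylsilyloxy)benzene | Brc1c(O[Si](C)(C)C(C)(C)C)cc(O[Si](C)(C)C(C)(C)C)cc1O[Si](C)(C)C(C)(C)C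
F5 | step 4 | 2,4,6-tris(tert-butyldimethylsilyloxy)phenyllithium | [Li]c1c(O[Si](C)(C)C(C)(C)C)cc(O[Si](C)(C)C(C)(C)C)cc1O[Si](C)(C)C(C)(C)C
F6 | step 4 | lithium (5Z,8Z,11Z,14Z,17Z)-1-[methoxy(methyl)amino]-1-[2,4,6-tris(tert-butyldimethylsilyloxy)phenyl]icosa-5,8,11,14,17-pentaen-1-olate (racemic at C1) | CC/C=C\C/C=C\C/C=C\C/C=C\C/C=C\CCCC(O[Li])(N(C)OC)c1c(O[Si](C)(C)C(C)(C)C)cc(O[Si](C)(C)C(C)(C)C)cc1O[Si](C)(C)C(C)(C)C
F7 | step 4 | (5Z,8Z,11Z,14Z,17Z)-1-[2,4,6-tris(tert-butyldimethylsilyloxy)phenyl]icosa-5,8,11,14,17-pentaen-1-one | CC/C=C\C/C=C\C/C=C\C/C=C\C/C=C\CCCC(=O)c1c(O[Si](C)(C)C(C)(C)C)cc(O[Si](C)(C)C(C)(C)C)cc1O[Si](C)(C)C(C)(C)C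
F8 | step 5 | (5Z,8Z,11Z,14Z,17Z)-icosa-5,8,11,14,17-pentaenoic acid | CC/C=C\C/C=C\C/C=C\C/C=C\C/C=C\CCCC(=O)O
F9 | step 5 | (5Z,8Z,11Z,13E,15S,17Z)-15-hydroperoxyicosa-5,8,11,13,17-pentaenoic acid | CC/C=C\C[C@H](OO)/C=C/C=C\C/C=C\C/C=C\CCCC(=O)O
F10 | step 5 | (5Z,8Z,11Z,13E,15S,17Z)-15-hydroxyicosa-5,8,11,13,17-pentaenoic acid | CC/C=C\C[C@H](O)/C=C/C=C\C/C=C\C/C=C\CCCC(=O)O
F11 | step 5 | (5Z,8Z,11Z,13E,15S,17Z)-15-hydroxy-N-methoxy-N-methylicosa-5,8,11,13,17-pentaenamide | CC/C=C\C[C@H](O)/C=C/C=C\C/C=C\C/C=C\CCCC(=O)N(C)OC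
F12 | step 5 | (5Z,8Z,11Z,13E,15S,17Z)-15-(tert-butyldimethylsilyloxy)-N-methoxy-N-methylicosa-5,8,11,13,17-pentaenamide | CC/C=C\C[C@H](O[Si](C)(C)C(C)(C)C)/C=C/C=C\C/C=C\C/C=C\CCCC(=O)N(C)OC
F13 | step 5 | lithium (5Z,8Z,11Z,13E,15S,17Z)-15-(tert-butyldimethylsilyloxy)-1-[methoxy(methyl)amino]-1-[2,4,6-tris(tert-butyldimethylsilyloxy)phenyl]icosa-5,8,11,13,17-pentaen-1-olate (mixture at C1) | CC/C=C\C[C@H](O[Si](C)(C)C(C)(C)C)/C=C/C=C\C/C=C\C/C=C\CCCC(O[Li])(N(C)OC)c1c(O[Si](C)(C)C(C)(C)C)cc(O[Si](C)(C)C(C)(C)C)cc1O[Si](C)(C)C(C)(C)C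
F14 | step 5 | (5Z,8Z,11Z,13E,15S,17Z)-15-(tert-butyldimethylsilyloxy)-1-[2,4,6-tris(tert-butyldimethylsilyloxy)phenyl]icosa-5,8,11,13,17-pentaen-1-one | CC/C=C\C[C@H](O[Si](C)(C)C(C)(C)C)/C=C/C=C\C/C=C\C/C=C\CCCC(=O)c1c(O[Si](C)(C)C(C)(C)C)cc(O[Si](C)(C)C(C)(C)C)cc1O[Si](C)(C)C(C)(C)C
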